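4 questions stand on one flask, the one followed on Saturday: each asks for c(target), in percent of the substrate charged, or for the option that raises it most.

* target, in percent of the substrate first charged, at 3.0 d
* what to do for the largest gain in target; "none" if nothing gains more than 2 percentage points (delta / theta / gamma / beta / none)
* target present, in percent of the substrate first charged, after theta
* target present, in percent of the substrate first charged, after beta

| flask | substrate | partner | temperature | remark | time |
|---|---|---|---|---|---|
| Saturday's | 0.50 M | 1.1 equiv | 35 °C | the very flask that is asked about, followed so far |  |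
| Sunday's | 1 M | 1.1 equiv | 41 °C | run made earlier |  |
| flask | 0.50 M | 1.10 equiv | 35 °C |  | 3.0 d |

- delta: at 3.0 d take out 90% of the by-product then present, then wait 6.0 d
- theta: at 3.0 d raise the temperature by 25 K, then wait 6.0 d
- gamma: at 3.0 d add partner, 100% of the amount charged, then wait 6.0 d
- beta: change nothing and wait 6.0 d more

- the volume of additions can be left aside
- what may be going on: intermediate <-> target; target <-> isomer of the product B; intermediate <-> isomer of the product A; substrate + partner -> intermediate + by-product

Saturday's run (percent of the substrate charged)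

| time / h | target / % | substrate / % |
|---|---|---|
| 3.00 | 44.4 | 16.7 |
| 5.00 | 44.8 | 9.9 |
| 8.00 | 39.4 | 5.9 |
| 12.0 | 35.2 | 2.0 |
| 20.0 | 27.0 | 1.3 |
| 30.0 | 19.8 | 0.5 |
| 40.0 | 15.5 | 0.7 |

Sunday's run (percent of the substrate charged)

| time / min | target / % | substrate / % |
|---|---|---|
| 8.00 | 6.9 | 61.8 |
| 12.0 | 11.4 | 50.5 |
| 20.0 | 20.8 | 37.7 |
| 25.0 | 27.4 | 31.3 |
| 40.0 | 38.5 | 22.9 |
| 60.0 | 45.5 | 13.2 |
| 90.0 | 47.5 | 9.4 |

(standard deviation of a reading: 0.5 percentage points)

The partner stands at 1.10 equiv, so in Saturday's flask the substrate is the limiting reagent. Hardly any substrate remains at 40.0 h, where it reads 0.7%, so delta and gamma, which act on the one-way step of substrate and partner, find little to work on at 3.0 d.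

But in Saturday's run c(target) reads highest, 44.8%, at 5.00 h and then falls, so 3.0 d lies on a tail, and this tail is reckoned here in logarithms. From 20.0 h to 40.0 h c(target) drops 0.241 of a power of ten, so it needs 83.0 h per factor of 10: its decade time.

The time 3.0 d lies 0.386 decades past the last reading, which gives 6.38% by this reckoning. But the last two readings give 94.0 h, longer than 83.0 h: at a scatter of 0.5 percentage points this is a hint that the fall slows, so 6.38% may lie low. Beta waits further along this fall, so this reckoning names theta, but both runs were held at one temperature, so the size of theta stays unread.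

The forecast says 10.5% (7% to 13.5%), above this reckoning, and names theta, with 14% (8% to 22%) after theta and 9.5% (5% to 13%) after beta, holding that "the 20–40 h readings extrapolate to a plateau near 9–10%".

Saturday's flask gives c(target) = 8.16% at 3.0 d, then 21.8% after theta, the best option at 14 points gained, and 5.38% after beta.

intermediate ⇌ target (K = 2.90, k = 0.0229 min⁻¹, Ea = 82.0 kJ mol⁻¹, ΔH = 2.00 kJ mol⁻¹); target ⇌ isomer of the product B (K = 0.370, k = 0.00118 min⁻¹, Ea = 111 kJ mol⁻¹, ΔH = 20.0 kJ mol⁻¹); intermediate ⇌ isomer of the product A (K = 49.0, k = 0.00342 min⁻¹, Ea = 108 kJ mol⁻¹, ΔH = −62.0 kJ mol⁻¹); substrate + partner → intermediate + by-product (k = 0.0408 M⁻¹ min⁻¹, Ea = 74.0 kJ mol⁻¹); (constants at 35 °C) At 3.0 d target in Saturday's flask is made at 0.318 of the rate at which it is used up, each step taken net. Under beta the decade time of this flask averages 798 h over the wait, ten times 83.0 h. A neighbouring flask is read at 30 h, inside the span that gave 83.0 h: carried on from the 20.0 h reading, 83.0 h gives 20.5%, and that flask holds 19.8%.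

(The runs were computed from invented constants, noise included.)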